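## Retrosynthetic overview
- Kuwanon A comes from a tris‑MOM flavone by global deprotection. That flavone comes from dehydrogenation of a 3‑prenylflavanone.
- **Key step:** an aryl radical (from the B‑ring 8‑iodochromene **13**, by halogen‑atom transfer) adds to C2 of 3‑prenylchromone **9**, forming the C2–C1′ bond.
- Chromone **9** comes from a 2′‑hydroxyaryl ketone, which comes from Hoesch acylation of phloroglucinol (**3**) with 5‑methylhex‑4‑enenitrile (**6**). The nitrile carries the future C3 prenyl. **3** is made from resorcinol by Ir‑catalysed C5 borylation/oxidation.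
- The B‑ring pyran is formed first, from resorcinol and prenal. Ring order: B‑ring pyran, then the A‑ring oxygenation pattern, then the pyranone C ring (Bredereck/cyclisation), then the radical C2‑arylation, then aromatisation of the C ring.

**Assumptions (one line each)**
- The target has no stereocentres (its only quaternary sp³ carbon carries two identical methyls), so no enantiocontrol is needed.
- The flavanone stereocentres made in Step 10 are erased in Step 11.
- Iodination of the MOM ether **12** is assumed to go para to OMOM (C8). C6 is hindered by the OMOM group.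

## Route

**Step 1**
Reactants: **1** resorcinol
Product: **2** 1,3‑diacetoxybenzene
Conditions: Ac2O, pyridine, DMAP (cat.), CH2Cl2, 0 °C to rt
Reagents that add atoms: acetic anhydride, CC(=O)OC(C)=O
Why: Simple O‑acylation gives a borylation‑compatible, sterically unbiased 1,3‑disubstituted arene.

**Step 2**
Reactants: **2**
Product: **3** phloroglucinol (1,3,5‑trihydroxybenzene)
Conditions: one pot: [Ir(OMe)(cod)]2 (1.5 mol %), dtbpy (3 mol %), B2pin2 (0.6 equiv), THF, 80 °C; then aq. NaOH, H2O2, 0 °C to rt; acidify (N2 throughout)
Reagents that add atoms: B2pin2, CC1(C)OB(OC1(C)C)B1OC(C)(C)C(C)(C)O1 (the boron is lost); H2O2, OO (supplies the new C–OH oxygen)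
Why: Sterically controlled Ir C–H borylation occurs only at C5, the position meta to both acetates. Oxidative workup converts C–B to C–OH and also hydrolyses both acetates.

**Step 3**
Reactants: **4** acetonitrile; **5** prenyl bromide
Product: **6** 5‑methylhex‑4‑enenitrile
Conditions: LiHMDS (1.0 equiv), MeCN (3 equiv), THF, −78 °C, add prenyl bromide, warm to rt
Reagents that add atoms: none
Why: SN2 alkylation of the nitrile α‑carbanion at the primary allylic carbon gives the C7 nitrile that carries the prenyl chain.

**Step 4**
Reactants: **3**, **6**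
Product: **7** 1‑(2,4,6‑trihydroxyphenyl)‑5‑methylhex‑4‑en‑1‑one
Conditions: ZnCl2, HCl (g), Et2O, 0 °C, 12 h; then H2O, 80 °C
Reagents that add atoms: water, O (hydrolyses the ketimine to the ketone C=O)
Why: Houben–Hoesch C‑acylation of the highly nucleophilic phloroglucinol gives a single mono‑acyl product, since all three free ring positions are equivalent.

**Step 5**
Reactants: **7**
Product: **8** 1‑[2‑hydroxy‑4,6‑bis(methoxymethoxy)phenyl]‑5‑methylhex‑4‑en‑1‑one
Conditions: MOMCl (2.2 equiv), K2CO3, acetone, rt
Reagents that add atoms: MOMCl, COCCl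
Why: The carbonyl‑chelated 2′‑OH is unreactive, so only the 4′‑ and 6′‑OH groups are protected. This is the standard selective protection of acylphloroglucinols.

**Step 6**
Reactants: **8**
Product: **9** 5,7‑bis(methoxymethoxy)‑3‑(3‑methylbut‑2‑en‑1‑yl)‑4H‑chromen‑4‑one
Conditions: tBuOCH(NMe2)2 (3 equiv), PhMe, 110 °C; then AcOH (5 equiv), 50 °C
Reagents that add atoms: Bredereck's reagent, CC(C)(C)OC(N(C)C)N(C)C (supplies C2)
Why: The α‑CH2 is formylated to an enaminone. The free 2′‑OH then does an intramolecular addition–elimination (loss of Me2NH) to close the pyranone. This is the Bredereck chromone synthesis; it gives C3‑prenyl and C2–H.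

**Step 7**
Reactants: **1** resorcinol; **10** prenal (3‑methylbut‑2‑enal)
Product: **11** 5‑hydroxy‑2,2‑dimethyl‑2H‑chromene
Conditions: pyridine, 115 °C (sealed tube), 24 h; chromatographic separation from the 7‑hydroxy isomer
Reagents that add atoms: none
Why: Phenol–enal condensation (Knoevenagel/oxa‑6π electrocyclisation) builds the 2,2‑dimethylchromene. Reaction at C2 of resorcinol gives the required 5‑OH isomer as the minor regioisomer.

**Step 8**
Reactants: **11**
Product: **12** 5‑(methoxymethoxy)‑2,2‑dimethyl‑2H‑chromene
Conditions: MOMCl, iPr2NEt, CH2Cl2, 0 °C to rt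
Reagents that add atoms: MOMCl, COCCl
Why: O‑Protection masks the phenol for iodination and radical chemistry, and the OMOM group sterically disfavours the ortho position C6.

**Step 9**
Reactants: **12**
Product: **13** 8‑iodo‑5‑(methoxymethoxy)‑2,2‑dimethyl‑2H‑chromene
Conditions: NIS, MeCN, 0 °C to rt, dark
Reagents that add atoms: N‑iodosuccinimide, O=C1CCC(=O)N1I
Why: Electrophilic aromatic iodination goes para to OMOM. C8 is also ortho to the ring oxygen, while C6 is hindered.

**Step 10 (key radical step)**
Reactants: **9**; **13** (2 equiv)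
Product: **14** 2‑[5‑(methoxymethoxy)‑2,2‑dimethyl‑2H‑chromen‑8‑yl]‑5,7‑bis(methoxymethoxy)‑3‑prenylchroman‑4‑one (racemic, mainly 2,3‑trans)
Conditions: 4CzIPN (2 mol %), Bu3N (3 equiv), H2O (10 equiv), MeCN, blue LEDs, rt, 16 h
Reagents that add atoms: none (only H is added)
Why: Proposed new method: the photogenerated α‑aminoalkyl radical abstracts iodine from **13** (halogen‑atom transfer, as in photochemical XAT hydroarylation of Michael acceptors). The resulting electron‑rich, nucleophilic aryl radical adds to C2 of the chromone. This is polarity‑matched and avoids the electron‑rich prenyl alkene. It gives a tertiary α‑keto radical at C3, which is reduced by the photocatalyst radical anion and protonated. The new C2/C3 stereocentres are set as a mixture and are removed in Step 11.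

**Step 11**
Reactants: **14**
Product: **15** 3‑prenyl‑2‑[5‑(methoxymethoxy)‑2,2‑dimethylchromen‑8‑yl]‑5,7‑bis(methoxymethoxy)chromen‑4‑one (tris‑MOM Kuwanon A)
Conditions: I2 (0.2 equiv), DMSO, 100 °C, 3 h
Reagents that add atoms: none
Why: Enolisation, C3 iodination, then E2 loss of HI (C2–H) with DMSO re‑oxidising iodide. This dehydrogenation gives the flavone and removes both stereocentres; prenyl groups survive these conditions in prenylflavone chemistry.

**Step 12**
Reactants: **15**
Product: **16** Kuwanon A
Conditions: conc. HCl (10 equiv), MeOH, 50 °C, 4 h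
Reagents that add atoms: none
Why: Acid hydrolysis of the three MOM acetals releases the 5‑, 7‑ and 4′‑OH groups. The chromene, prenyl alkene and flavone are stable to dilute HCl/MeOH.

## Compound list
1 | resorcinol | Oc1cccc(O)c1 | starting material
2 | 1,3‑diacetoxybenzene | CC(=O)Oc1cccc(OC(C)=O)c1 | intermediate
3 | phloroglucinol | Oc1cc(O)cc(O)c1 | intermediate
4 | acetonitrile | CC#N | starting material
5 | prenyl bromide | CC(C)=CCBr | starting material
6 | 5‑methylhex‑4‑enenitrile | CC(C)=CCCC#N | intermediate
7 | 1‑(2,4,6‑trihydroxyphenyl)‑5‑methylhex‑4‑en‑1‑one | CC(C)=CCCC(=O)c1c(O)cc(O)cc1O | intermediate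
8 | 1‑[2‑hydroxy‑4,6‑bis(MOM‑oxy)phenyl]‑5‑methylhex‑4‑en‑1‑one | CC(C)=CCCC(=O)c1c(O)cc(OCOC)cc1OCOC | intermediate
9 | 3‑prenyl‑5,7‑bis(MOM‑oxy)chromone | CC(C)=CCc1coc2cc(OCOC)cc(OCOC)c2c1=O | intermediate
10 | prenal | CC(C)=CC=O | starting material
11 | 5‑hydroxy‑2,2‑dimethyl‑2H‑chromene | CC1(C)C=Cc2c(O)cccc2O1 | intermediate
12 | 5‑MOM‑oxy‑2,2‑dimethyl‑2H‑chromene | CC1(C)C=Cc2c(OCOC)cccc2O1 | intermediate
13 | 8‑iodo‑5‑MOM‑oxy‑2,2‑dimethyl‑2H‑chromene | CC1(C)C=Cc2c(OCOC)ccc(I)c2O1 | intermediate
14 | 3‑prenyl‑2‑(chromenyl)‑5,7‑bis(MOM‑oxy)flavanone (racemic) | CC(C)=CCC1C(=O)c2c(OCOC)cc(OCOC)cc2OC1c3ccc(OCOC)c4C=CC(C)(C)Oc34 | intermediate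
15 | tris‑MOM Kuwanon A | CC(C)=CCc1c(-c2ccc(OCOC)c3C=CC(C)(C)Oc23)oc2cc(OCOC)cc(OCOC)c2c1=O | intermediate
16 | Kuwanon A | CC(C)=CCc1c(-c2ccc(O)c3c2OC(C)(C)C=C3)oc2cc(O)cc(O)c2c1=O | target

## Totals
- Total steps: 12.
- Longest linear sequence: 8 (1 → 2 → 3 → 7 → 8 → 9 → 14 → 15 → 16, i.e. Steps 1, 2, 4, 5, 6, 10, 11, 12).

## Three steps most likely to fail
1. **Step 10 (radical hydroarylation).** The aryl radical may be quenched by H‑abstraction from Bu3N or by 1,5‑HAT from the gem‑dimethyl group, and the chromone is electron‑rich.
   - Fallback: switch to a polar assembly. Vilsmeier‑formylate **12** at C8, do a Claisen–Schmidt condensation with ketone **8** to the α‑prenyl chalcone, then close the flavone with I2/DMSO.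
2. **Step 7 (regioselectivity and yield).** Resorcinol plus prenal gives mainly the 7‑hydroxy chromene, with the 5‑hydroxy isomer as a minor product.
   - Fallback: bis‑MOM resorcinol, C2 lithiation between the two OMOM groups, then add prenal. Lewis‑acid ionisation with ring closure onto the neighbouring OMOM oxygen, with MOM loss, gives **12** regiospecifically.
3. **Step 4 (Hoesch with an alkenyl nitrile).** HCl may add to the trisubstituted alkene, or the tertiary cation may alkylate phloroglucinol.
   - Fallback: take the 1,3,5‑tris(MOM‑oxy)benzene route: C–H lithiation, acylation with the Weinreb amide of 5‑methylhex‑4‑enoic acid, then selective removal of the MOM group ortho to the ketone.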